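Backbone carbons are numbered C1–C24 from the isopropenyl end written first. Everything rests on the C15–C16 bond: C15, the methyl-bearing quaternary carbon of the C14–C15 oxirane, is the retron of alkyl addition to an α-chloro methyl ketone. Two lactone-derived chain Grignard reagents are added in turn to C2-symmetric (3R,6R)-3,6-dichlorooctane-2,7-dione (C10–C15). In the key step the C16–C24 Grignard adds to the C15 ketone of a chlorohydrin/chloro ketone carrying C1–C15; the C14–Cl dipole (Cornforth model) sets C15, and base then closes both oxiranes by 3-exo-tet displacement, so no oxidant ever meets the four 1,1-disubstituted alkenes.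

Key step: step 20

Remark 1: read from the SMILES, the target is 3R,7R,10S,11S,14S,15S,18R,22S; C3 and C22 have opposite configuration, so the two C13 side chains are diastereomers and are made separately.
Remark 2: the ligand and catalyst antipodes written in steps 1, 2 and 16 are those expected to give the stated configurations; each sense is to be confirmed on the first batch and the antipode exchanged if needed.

**Left-hand chain (C1–C9)**

Step 1
Reactants: 1 α-methylene-γ-butyrolactone (3-methylideneoxolan-2-one)
Product: 2 (R)-α-methyl-γ-butyrolactone [(3R)-3-methyloxolan-2-one]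
Conditions: H2 (100 atm), Ru(OAc)2[(S)-BINAP] (0.2 mol%), CH2Cl2, 50 °C
Reagents that add atoms: none
Why: Ru–BINAP asymmetric hydrogenation of an exocyclic α-alkylidene lactone, in which the ligand antipode selects the enantioface of the C=C and so sets the methyl-bearing centre as R.

Step 2
Reactants: 1 α-methylene-γ-butyrolactone
Product: 3 (S)-α-methyl-γ-butyrolactone [(3S)-3-methyloxolan-2-one]
Conditions: H2 (100 atm), Ru(OAc)2[(R)-BINAP] (0.2 mol%), CH2Cl2, 50 °C
Reagents that add atoms: none
Why: The same Ru–BINAP asymmetric hydrogenation with the antipodal ligand, which should set the methyl-bearing centre as S.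

Step 3
Reactants: 2 (R)-α-methyl-γ-butyrolactone
Product: 4 (3R)-5-hydroxy-3-methylpentan-2-one
Conditions: MeLi (1.05 equiv), THF, −78 °C; AcOH, −78 °C
Reagents that add atoms: methyllithium, [Li]C
Why: Mono-addition of an organolithium to a lactone, in which the tetrahedral lithium lactolate survives at −78 °C and gives the γ-hydroxy ketone only on cold protonation, so no second addition is expected and the α-centre is carried over unchanged.

Step 4
Reactants: 4 (3R)-5-hydroxy-3-methylpentan-2-one
Product: 5 (3R)-3,4-dimethylpent-4-en-1-ol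
Conditions: Zn, CH2Br2, TiCl4, THF (pre-formed reagent); then 4, CH2Cl2, 0 °C → rt
Reagents that add atoms: dibromomethane, BrCBr
Why: Takai–Lombardo methylenation, a non-basic carbonyl olefination that tolerates the free hydroxyl and should not enolise the ketone, so the adjacent CH(CH3) centre keeps its configuration.

Step 5
Reactants: 5 (3R)-3,4-dimethylpent-4-en-1-ol
Product: 6 (3R)-5-iodo-2,3-dimethylpent-1-ene
Conditions: I2, PPh3, imidazole, CH2Cl2, 0 °C → rt
Reagents that add atoms: iodine, II
Why: Appel-type iodination of a primary alcohol by SN2 displacement of the oxyphosphonium at CH2, which touches neither the stereocentre nor the alkene.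

Step 6
Reactants: 6 (3R)-5-iodo-2,3-dimethylpent-1-ene; 2 (R)-α-methyl-γ-butyrolactone
Product: 8 (3R,7R)-1-hydroxy-3,7,8-trimethylnon-8-en-4-one, via alkyllithium 7 (not isolated)
Conditions: t-BuLi (2.1 equiv), Et2O–pentane, −78 °C; then added to 2 (1.2 equiv), THF, −78 °C; AcOH, −78 °C
Reagents that add atoms: none
Why: Iodine–lithium exchange followed by mono-addition of the primary alkyllithium to the lactone (lactolate stable at −78 °C); both stereocentres come unchanged from 6 and 2.

Step 7
Reactants: 8 (3R,7R)-1-hydroxy-3,7,8-trimethylnon-8-en-4-one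
Product: 9 (3R,7R)-3,7,8-trimethyl-4-methylidenenon-8-en-1-ol
Conditions: Zn, CH2Br2, TiCl4, THF (pre-formed reagent); then 8, CH2Cl2, 0 °C → rt
Reagents that add atoms: dibromomethane, BrCBr
Why: Takai–Lombardo methylenation of the ketone under non-basic conditions, so the α-CH(CH3) centre is not epimerised and the hydroxyl and isopropenyl group are tolerated.

Step 8
Reactants: 9 (3R,7R)-3,7,8-trimethyl-4-methylidenenon-8-en-1-ol
Product: 10 (3R,7R)-9-bromo-2,3,7-trimethyl-6-methylidenenon-1-ene
Conditions: CBr4, PPh3, CH2Cl2, 0 °C
Reagents that add atoms: carbon tetrabromide, BrC(Br)(Br)Br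
Why: Appel bromination of the primary alcohol (SN2 at CH2), which leaves both stereocentres and both 1,1-disubstituted alkenes untouched.

**Right-hand chain (C16–C24)**

Step 9
Reactants: 3 (S)-α-methyl-γ-butyrolactone
Product: 11 (3S)-5-hydroxy-3-methylpentan-2-one
Conditions: MeLi (1.05 equiv), THF, −78 °C; AcOH, −78 °C
Reagents that add atoms: methyllithium, [Li]C
Why: Mono-addition of methyllithium to the lactone through a lactolate that is stable at −78 °C, as in step 3, with the α-centre carried over.

Step 10
Reactants: 11 (3S)-5-hydroxy-3-methylpentan-2-one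
Product: 12 (3S)-3,4-dimethylpent-4-en-1-ol
Conditions: Zn, CH2Br2, TiCl4, THF (pre-formed reagent); then 11, CH2Cl2, 0 °C → rt
Reagents that add atoms: dibromomethane, BrCBr
Why: Takai–Lombardo methylenation, non-basic, so the α-stereocentre should be preserved.

Step 11
Reactants: 12 (3S)-3,4-dimethylpent-4-en-1-ol
Product: 13 (3S)-5-iodo-2,3-dimethylpent-1-ene
Conditions: I2, PPh3, imidazole, CH2Cl2, 0 °C → rt
Reagents that add atoms: iodine, II
Why: Appel-type iodination of the primary alcohol, with no stereocentre involved.

Step 12
Reactants: 13 (3S)-5-iodo-2,3-dimethylpent-1-ene; 2 (R)-α-methyl-γ-butyrolactone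
Product: 15 (3R,7S)-1-hydroxy-3,7,8-trimethylnon-8-en-4-one, via alkyllithium 14 (not isolated)
Conditions: t-BuLi (2.1 equiv), Et2O–pentane, −78 °C; then added to 2 (1.2 equiv), THF, −78 °C; AcOH, −78 °C
Reagents that add atoms: none
Why: Iodine–lithium exchange and mono-addition of the alkyllithium to the lactone, which joins the S terminal unit to the R internal unit without touching either centre.

Step 13
Reactants: 15 (3R,7S)-1-hydroxy-3,7,8-trimethylnon-8-en-4-one
Product: 16 (3R,7S)-3,7,8-trimethyl-4-methylidenenon-8-en-1-ol
Conditions: Zn, CH2Br2, TiCl4, THF (pre-formed reagent); then 15, CH2Cl2, 0 °C → rt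
Reagents that add atoms: dibromomethane, BrCBr
Why: Takai–Lombardo methylenation without enolisation of the α-branched ketone.

Step 14
Reactants: 16 (3R,7S)-3,7,8-trimethyl-4-methylidenenon-8-en-1-ol
Product: 17 (3S,7R)-9-bromo-2,3,7-trimethyl-6-methylidenenon-1-ene
Conditions: CBr4, PPh3, CH2Cl2, 0 °C
Reagents that add atoms: carbon tetrabromide, BrC(Br)(Br)Br
Why: Appel bromination of the primary alcohol, with stereocentres and alkenes untouched.

**C2-symmetric linchpin (C10–C15)**

Step 15
Reactants: 18 cyclohexene
Product: 19 hexanedial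
Conditions: O3, CH2Cl2, −78 °C; Me2S, −78 °C → rt; used as a fresh solution
Reagents that add atoms: ozone, [O-][O+]=O
Why: Ozonolysis with reductive work-up cleaves the ring C=C to the 1,6-dialdehyde that holds all six core carbons.

Step 16
Reactants: 19 hexanedial
Product: 20 (2R,5R)-2,5-dichlorohexanedial
Conditions: NCS (2.6 equiv), (2S,5S)-2,5-diphenylpyrrolidine (20 mol%), CH2Cl2, 0 °C → rt; pentane, filtration; used crude at once
Reagents that add atoms: N-chlorosuccinimide, O=C1CCC(=O)N1Cl
Why: Enamine-catalysed α-chlorination of aldehydes, in which the C2-symmetric amine shields one enamine face so that each CHCl centre is set R by the catalyst, while the absence of an acid co-catalyst should keep intramolecular aldolisation slower than chlorination.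

Step 17
Reactants: 20 (2R,5R)-2,5-dichlorohexanedial
Product: 21 (3R,6R)-3,6-dichlorooctane-2,7-diol (mixture of carbinol epimers)
Conditions: MeMgBr (2.4 equiv), THF–Et2O, −78 °C; AcOH, −78 °C
Reagents that add atoms: methylmagnesium bromide, C[Mg]Br
Why: Grignard addition to the α-chloro aldehydes at −78 °C, where the chlorohydrin magnesium alkoxides do not close or epimerise; the new carbinol centres are irrelevant because they are oxidised next.

Step 18
Reactants: 21 (3R,6R)-3,6-dichlorooctane-2,7-diol
Product: 22 (3R,6R)-3,6-dichlorooctane-2,7-dione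
Conditions: Dess–Martin periodinane (2.5 equiv), CH2Cl2, 0 °C → rt
Reagents that add atoms: none
Why: Dess–Martin oxidation of both secondary chlorohydrins under base-free conditions that should not epimerise the CHCl centres; the meso isomer, which carries most of the minor enantiomeric series, is removed here by crystallisation or chromatography.

**Fragment unions**

Step 19
Reactants: 10 (3R,7R)-9-bromo-2,3,7-trimethyl-6-methylidenenon-1-ene; 22 (3R,6R)-3,6-dichlorooctane-2,7-dione
Product: 24 (3R,6R,7S,10R,14R)-3,6-dichloro-7-hydroxy-7,10,14,15-tetramethyl-11-methylidenehexadec-15-en-2-one, via Grignard reagent 23 (not isolated)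
Conditions: Mg, THF, 40 °C; then added slowly to 22 (3 equiv), THF–Et2O, −78 °C; AcOH, −78 °C; excess 22 recovered
Reagents that add atoms: none
Why: Cornforth-controlled Grignard addition to one of the two homotopic ketones of the dione used in excess, with C–Cl antiperiplanar to C=O and attack past H setting the carbinol carbon (C10) as S, while the cold acidic quench keeps the chlorohydrin open so that the remaining α-chloro ketone never meets base.

Step 20
Reactants: 17 (3S,7R)-9-bromo-2,3,7-trimethyl-6-methylidenenon-1-ene; 24 (3R,6R,7S,10R,14R)-3,6-dichloro-7-hydroxy-7,10,14,15-tetramethyl-11-methylidenehexadec-15-en-2-one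
Product: 27 CNP0269398.1, (3R,7R,10S,11S,14S,15S,18R,22S)-10,11:14,15-diepoxy-2,3,7,10,15,18,22,23-octamethyl-6,19-dimethylidenetetracosa-1,23-diene, via Grignard reagent 25 (not isolated), via bis-chlorohydrin 26 (not isolated)
Conditions: Mg, THF, 40 °C; 25 (2.3 equiv) added to 24, THF–Et2O, −78 °C; AcOH, −78 °C; then K2CO3, MeOH, 23 °C
Reagents that add atoms: none
Why: The first equivalent of 25 deprotonates the tertiary hydroxyl of 24 and the second adds to the C15 carbonyl through the Cornforth transition state, in which C14–Cl lies antiperiplanar to C=O and the nucleophile passes the small C14–H and not the C13 chain, which should set C15 as S; this is the 1,2-addition of a Grignard reagent to an α-chloro ketone followed by chlorohydrin-to-epoxide closure, the reaction type of the Cornforth olefin synthesis. With K2CO3/MeOH each tertiary alkoxide then displaces the vicinal secondary chloride from the rear, closing the C10–C11 and the C14–C15 oxirane by 3-exo-tet ring closure with inversion at C11 and C14 (R to S), which gives trans-oxiranes with C9 and C16 anti to the C12–C13 tether. The one new stereocentre, C15, is controlled by the existing C14–Cl centre (1,2-induction); C10 was set the same way in step 19 and no other centre is touched. The step needs π-facial selectivity at C15, 1,2-addition in preference to enolisation or attack at C–Cl, and 3-exo closure in preference to 6-exo attack on the distal chloride. These are secured by the fixed dipole alignment of the α-chloro ketone, by adding an unhindered primary Grignard reagent to a methyl ketone at −78 °C, and by the kinetic preference of a chlorohydrin alkoxide for three-membered ring closure. The four 1,1-disubstituted alkenes are inert to every reagent in this step.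

**Compound list**

1 | α-methylene-γ-butyrolactone (3-methylideneoxolan-2-one) | C=C1CCOC1=O | starting material
2 | (R)-α-methyl-γ-butyrolactone | C[C@@H]1CCOC1=O | intermediate
3 | (S)-α-methyl-γ-butyrolactone | C[C@H]1CCOC1=O | intermediate
4 | (3R)-5-hydroxy-3-methylpentan-2-one | CC(=O)[C@H](C)CCO | intermediate
5 | (3R)-3,4-dimethylpent-4-en-1-ol | C=C(C)[C@H](C)CCO | intermediate
6 | (3R)-5-iodo-2,3-dimethylpent-1-ene | C=C(C)[C@H](C)CCI | intermediate
7 | [(3R)-3,4-dimethylpent-4-en-1-yl]lithium | C=C(C)[C@H](C)CC[Li] | intermediate (not isolated)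
8 | (3R,7R)-1-hydroxy-3,7,8-trimethylnon-8-en-4-one | C=C(C)[C@H](C)CCC(=O)[C@H](C)CCO | intermediate
9 | (3R,7R)-3,7,8-trimethyl-4-methylidenenon-8-en-1-ol | C=C(C)[C@H](C)CCC(=C)[C@H](C)CCO | intermediate
10 | (3R,7R)-9-bromo-2,3,7-trimethyl-6-methylidenenon-1-ene | C=C(C)[C@H](C)CCC(=C)[C@H](C)CCBr | intermediate
11 | (3S)-5-hydroxy-3-methylpentan-2-one | CC(=O)[C@@H](C)CCO | intermediate
12 | (3S)-3,4-dimethylpent-4-en-1-ol | C=C(C)[C@@H](C)CCO | intermediate
13 | (3S)-5-iodo-2,3-dimethylpent-1-ene | C=C(C)[C@@H](C)CCI | intermediate
14 | [(3S)-3,4-dimethylpent-4-en-1-yl]lithium | C=C(C)[C@@H](C)CC[Li] | intermediate (not isolated)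
15 | (3R,7S)-1-hydroxy-3,7,8-trimethylnon-8-en-4-one | C=C(C)[C@@H](C)CCC(=O)[C@H](C)CCO | intermediate
16 | (3R,7S)-3,7,8-trimethyl-4-methylidenenon-8-en-1-ol | C=C(C)[C@@H](C)CCC(=C)[C@H](C)CCO | intermediate
17 | (3S,7R)-9-bromo-2,3,7-trimethyl-6-methylidenenon-1-ene | C=C(C)[C@@H](C)CCC(=C)[C@H](C)CCBr | intermediate
18 | cyclohexene | C1=CCCCC1 | starting material
19 | hexanedial | O=CCCCCC=O | intermediate
20 | (2R,5R)-2,5-dichlorohexanedial | O=C[C@H](Cl)CC[C@@H](Cl)C=O | intermediate
21 | (3R,6R)-3,6-dichlorooctane-2,7-diol (carbinol epimers) | CC(O)[C@H](Cl)CC[C@@H](Cl)C(C)O | intermediate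
22 | (3R,6R)-3,6-dichlorooctane-2,7-dione | CC(=O)[C@H](Cl)CC[C@@H](Cl)C(C)=O | intermediate
23 | [(3R,7R)-3,7,8-trimethyl-4-methylidenenon-8-en-1-yl]magnesium bromide | C=C(C)[C@H](C)CCC(=C)[C@H](C)CC[Mg]Br | intermediate (not isolated)
24 | (3R,6R,7S,10R,14R)-3,6-dichloro-7-hydroxy-7,10,14,15-tetramethyl-11-methylidenehexadec-15-en-2-one | C=C(C)[C@H](C)CCC(=C)[C@H](C)CC[C@](C)(O)[C@H](Cl)CC[C@@H](Cl)C(C)=O | intermediate
25 | [(3R,7S)-3,7,8-trimethyl-4-methylidenenon-8-en-1-yl]magnesium bromide | C=C(C)[C@@H](C)CCC(=C)[C@H](C)CC[Mg]Br | intermediate (not isolated)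
26 | (3R,7R,10S,11R,14R,15S,18R,22S)-11,14-dichloro-2,3,7,10,15,18,22,23-octamethyl-6,19-dimethylidenetetracosa-1,23-diene-10,15-diol | C=C(C)[C@H](C)CCC(=C)[C@H](C)CC[C@](C)(O)[C@H](Cl)CC[C@@H](Cl)[C@@](C)(O)CC[C@@H](C)C(=C)CC[C@H](C)C(=C)C | intermediate (not isolated)
27 | CNP0269398.1, (3R,7R,10S,11S,14S,15S,18R,22S)-10,11:14,15-diepoxy-2,3,7,10,15,18,22,23-octamethyl-6,19-dimethylidenetetracosa-1,23-diene | C=C(C)[C@H](C)CCC(=C)[C@H](C)CC[C@]1(C)O[C@H]1CC[C@@H]1O[C@@]1(C)CC[C@@H](C)C(=C)CC[C@H](C)C(=C)C | target

**Step count and risks**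

Total: 20 steps. Longest linear sequence: 9 steps (1, 3, 4, 5, 6, 7, 8, 19, 20).

Step 20 (key step). What may go wrong: erosion of π-facial selectivity in the addition to the C15 carbonyl (attack past the C13 chain, leading to the cis-oxirane), or enolisation of the α-chloro ketone by the basic Grignard reagent with loss of the C14 configuration. The fallback replaces substrate control by a stereospecific cross-coupling and a catalyst-controlled epoxidation; it sets out from bromides 10 and 17 and comes back at 27. Commercial octa-2,6-diyne is hydrozirconated with excess Cp2Zr(H)Cl (equilibration places zirconium on the methyl-bearing carbons) and iodinated to (2E,6E)-2,7-diiodoocta-2,6-diene F1. The alkylzinc bromide made from 10 (Mg, then ZnBr2) is coupled with excess F1 under palladium catalysis (Negishi coupling) to the vinyl iodide (3R,7R,10E,14E)-15-iodo-2,3,7,10-tetramethyl-6-methylidenehexadeca-1,10,14-triene F2. A second Negishi coupling with the alkylzinc bromide from 17 forms the C15–C16 bond with retention of the E geometry and gives the hexaene (3R,7R,10E,14E,18R,22S)-2,3,7,10,15,18,22,23-octamethyl-6,19-dimethylidenetetracosa-1,10,14,23-tetraene F3. Shi epoxidation with the L-fructose-derived ketone antipode (chosen for the S,S sense) and a limited amount of Oxone should epoxidise the two electron-richer trisubstituted alkenes in preference to the four branched 1,1-disubstituted ones and give 27; the weak point of this fallback is that chemoselectivity.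

Step 16. What may go wrong: intramolecular aldolisation of hexanedial, in which the enamine of one terminus attacks the other terminus (the more so once that terminus has become an electrophilic α-chloro aldehyde), competing with chlorination. The fallback chlorinates one terminus at a time with the other masked; it sets out from cyclohexene 18 and comes back at diol 21. Ozonolysis of 18 in MeOH–CH2Cl2 with TsOH, then NaHCO3 and Me2S, gives 6,6-dimethoxyhexanal F4. The same enamine chlorination gives (2R)-2-chloro-6,6-dimethoxyhexanal F5, and MeMgBr gives (3R)-3-chloro-7,7-dimethoxyheptan-2-ol F6. Aqueous acid releases (5R)-5-chloro-6-hydroxyheptanal F7; a second catalyst-controlled chlorination gives (2R,5R)-2,5-dichloro-6-hydroxyheptanal F8; MeMgBr (2.2 equiv) then returns to 21.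

Step 19. What may go wrong: over-addition (both ketones of the dione reacting) and enolisation by the Grignard reagent, or loss of material when the mono-adduct is separated from the excess dione. The fallback breaks the symmetry at the oxidation level before the union; it sets out from diol 21 and comes back at 24. Mono-oxidation of 21 with one equivalent of Dess–Martin periodinane gives the ketol (3R,6R)-3,6-dichloro-7-hydroxyoctan-2-one F9, with recovered 21 recycled and over-oxidised material being dione 22 itself. The secondary hydroxyl of F9 is deprotonated with t-BuMgCl (1.0 equiv) at −78 °C and Grignard reagent 23 (made from 10 as in step 19) is added under the same Cornforth control to give (3R,6R,7S,10R,14R)-3,6-dichloro-7,10,14,15-tetramethyl-11-methylidenehexadec-15-ene-2,7-diol F10. Dess–Martin oxidation, which touches only the secondary alcohol, returns to 24.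

Further compounds
F1 | step 20 | (2E,6E)-2,7-diiodoocta-2,6-diene | C/C(I)=C\CC/C=C(\C)I
F2 | step 20 | (3R,7R,10E,14E)-15-iodo-2,3,7,10-tetramethyl-6-methylidenehexadeca-1,10,14-triene | C=C(C)[C@H](C)CCC(=C)[C@H](C)CC/C(C)=C/CC/C=C(\C)I
F3 | step 20 | (3R,7R,10E,14E,18R,22S)-2,3,7,10,15,18,22,23-octamethyl-6,19-dimethylidenetetracosa-1,10,14,23-tetraene | C=C(C)[C@H](C)CCC(=C)[C@H](C)CC/C(C)=C/CC/C=C(\C)CC[C@@H](C)C(=C)CC[C@H](C)C(=C)C
F4 | step 16 | 6,6-dimethoxyhexanal | COC(OC)CCCCC=O
F5 | step 16 | (2R)-2-chloro-6,6-dimethoxyhexanal | COC(OC)CCC[C@@H](Cl)C=O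
F6 | step 16 | (3R)-3-chloro-7,7-dimethoxyheptan-2-ol (C2 epimers) | COC(OC)CCC[C@@H](Cl)C(C)O
F7 | step 16 | (5R)-5-chloro-6-hydroxyheptanal (C6 epimers) | O=CCCC[C@@H](Cl)C(C)O
F8 | step 16 | (2R,5R)-2,5-dichloro-6-hydroxyheptanal (C6 epimers) | O=C[C@H](Cl)CC[C@@H](Cl)C(C)O
F9 | step 19 | (3R,6R)-3,6-dichloro-7-hydroxyoctan-2-one (C7 epimers) | CC(=O)[C@H](Cl)CC[C@@H](Cl)C(C)O
F10 | step 19 | (3R,6R,7S,10R,14R)-3,6-dichloro-7,10,14,15-tetramethyl-11-methylidenehexadec-15-ene-2,7-diol (C2 epimers) | C=C(C)[C@H](C)CCC(=C)[C@H](C)CC[C@](C)(O)[C@H](Cl)CC[C@@H](Cl)C(C)O
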